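**Retrosynthetic overview**
- The enal is unmasked last: a tertiary isopropenyl carbinol on the ring is turned into the (Z)-enal by an oxidative 1,3-transposition of oxygen, then the side-chain silyl ether is removed.
- The myristoyloxypropyl arm comes from an allyl group (hydroboration, then acylation); the isopropenyl carbinol comes from a ring ketone.
- The ring ketone with its quaternary centre comes from a 4-hydroxy-3,4-dimethylcyclohexenone, a side-chain Grignard reagent and allyl bromide (alkoxide-directed conjugate addition, then enolate allylation).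
- The hydroxy-enone comes from 3,4-dimethylphenol by a catalytic enantioselective para-hydroxylative dearomatization (the key C–O bond, which sets the carbinol centre) and one selective hydrogenation. The only ring is bought as the arene; no ring is formed.
- The side chain comes from 5-bromo-2-methylpent-2-ene and geranyl chloride (SeO2 oxidation, barium-mediated geranylation, Sharpless kinetic resolution, silylation).

Assumption: the (R,R)-antipode of the catalyst below is taken to give the (S)-quinol; if it gives (R), the equally accessible (S,S)-antipode is used.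

Catalyst for step 1, ArI*: (2R,2'R)-2,2'-[(2-iodo-1,3-phenylene)bis(oxy)]bis{N-[2,4-dimethyl-6-(pyrrolidine-1-carbonyl)phenyl]propanamide}, SMILES C[C@@H](Oc1cccc(O[C@H](C)C(=O)Nc2c(C)cc(C)cc2C(=O)N2CCCC2)c1I)C(=O)Nc1c(C)cc(C)cc1C(=O)N1CCCC1.

Abbreviation used in names: SC = (3E,5R,7E)-5-[tert-butyl(dimethyl)silyl]oxy-4,8,12-trimethyltrideca-3,7,11-trien-1-yl.

**Route**

Step 1
Reactants: 1 3,4-dimethylphenol
Product: 2 (4S)-4-hydroxy-3,4-dimethylcyclohexa-2,5-dien-1-one
Conditions: ArI* (10 mol%), mCPBA (1.2 equiv), MeCN/H2O 9:1, −20 °C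
Reagents that add atoms: water, O
Why: Proposed new method: mCPBA oxidises the aryl iodide to a chiral trivalent-iodine species that binds the phenol oxygen, the folded lactamide arms cover one face of the aryloxy ligand while their pendant amide carbonyls hydrogen-bond and steer water onto the methyl-bearing para carbon of the open face as the iodoarene is reductively expelled, so the tertiary C–O bond and the (S) carbinol centre (the only source of ring chirality) form in one event; the closest known reaction types are chiral aryl-iodide-catalysed ortho-spirolactonising dearomatization of phenols and the racemic PhI(OAc)2/water para-quinol synthesis.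

Step 2
Reactants: 2 (4S)-4-hydroxy-3,4-dimethylcyclohexa-2,5-dien-1-one
Product: 3 (4S)-4-hydroxy-3,4-dimethylcyclohex-2-en-1-one
Conditions: H2 (1 atm), RhCl(PPh3)3 (5 mol%), benzene, 23 °C
Reagents that add atoms: none
Why: Chemoselective homogeneous hydrogenation, as in the classical 1,2-reduction of cross-conjugated dienones: the unhindered disubstituted enone C=C is reduced much faster than the trisubstituted β-methyl enone C=C, and the stereocentre is untouched.

Step 3
Reactants: 4 5-bromo-2-methylpent-2-ene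
Product: 6 (2E)-5-bromo-2-methylpent-2-enal, via (2E)-5-bromo-2-methylpent-2-en-1-ol 5 (not isolated)
Conditions: SeO2 (1.2 equiv), 1,4-dioxane/H2O 20:1, 90 °C
Reagents that add atoms: selenium dioxide, O=[Se]=O
Why: Riley-type SeO2 allylic oxidation (ene reaction then [2,3]-sigmatropic shift) attacks the (E)-methyl of the gem-dimethyl alkene selectively and oxidises the allylic alcohol 5 on to the (E)-enal.

Step 4
Reactants: 7 geranyl chloride, 6 (2E)-5-bromo-2-methylpent-2-enal
Product: 9 rac-(3E,7E)-1-bromo-4,8,12-trimethyltrideca-3,7,11-trien-5-ol, via geranylbarium chloride 8 (not isolated)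
Conditions: BaI2, Li(C12H10) (lithium biphenylide, 2 equiv), THF, 23 °C; 7, −78 °C; then 6, −78 °C; aq. NH4Cl
Reagents that add atoms: none
Why: α-Selective allylbarium carbonyl addition: geranylbarium chloride attacks the aldehyde 1,2 through its unsubstituted carbon with retention of the E alkene, giving the linear homoallylic alcohol as the racemate.

Step 5
Reactants: 9 rac-(3E,7E)-1-bromo-4,8,12-trimethyltrideca-3,7,11-trien-5-ol
Product: 10 (3E,5R,7E)-1-bromo-4,8,12-trimethyltrideca-3,7,11-trien-5-ol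
Conditions: Ti(OiPr)4 (0.2 equiv), L-(+)-diisopropyl tartrate (0.24 equiv), tBuOOH (0.6 equiv), 4 Å MS, CH2Cl2, −20 °C
Reagents that add atoms: none
Why: Sharpless kinetic resolution by asymmetric epoxidation: with L-(+)-tartrate the (5S)-enantiomer of this (E)-trisubstituted secondary allylic alcohol is epoxidised much faster, so the (5R)-alcohol is recovered in high ee at about 55% conversion (at most about 45% yield).

Step 6
Reactants: 10 (3E,5R,7E)-1-bromo-4,8,12-trimethyltrideca-3,7,11-trien-5-ol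
Product: 11 tert-butyl{[(3E,5R,7E)-1-bromo-4,8,12-trimethyltrideca-3,7,11-trien-5-yl]oxy}dimethylsilane
Conditions: TBSOTf, 2,6-lutidine, CH2Cl2, −78 °C
Reagents that add atoms: tert-butyldimethylsilyl triflate, CC(C)(C)[Si](C)(C)OS(=O)(=O)C(F)(F)F
Why: Standard silylation of a hindered secondary alcohol; the ether masks the alcohol through the Grignard, acylation and chromium steps.

Step 7
Reactants: 11 tert-butyl{[(3E,5R,7E)-1-bromo-4,8,12-trimethyltrideca-3,7,11-trien-5-yl]oxy}dimethylsilane, 3 (4S)-4-hydroxy-3,4-dimethylcyclohex-2-en-1-one, 12 allyl bromide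
Product: 17 (2R,3R,4S)-4-hydroxy-3,4-dimethyl-2-(prop-2-en-1-yl)-3-SC-cyclohexan-1-one, via Grignard reagent 13 (not isolated), via chloromagnesium alkoxide 14 (not isolated), via magnesium enolate 15 (not isolated), via C2 epimer 16 (not isolated)
Conditions: 11, Mg, THF, 23 °C; separately 3, t-BuMgCl (1 equiv), THF, −78 °C; combine, −78 → 0 °C; 12, DMPU, −20 → 23 °C; then NaOMe (cat.), MeOH, 23 °C
Reagents that add atoms: none
Why: Alkoxide-directed (chelation-controlled) Grignard conjugate addition then enolate alkylation, as known for quinol and γ-hydroxy-enone or -nitrile alkoxides: an alkylmagnesium alkoxide delivers the chain intramolecularly to the β-carbon on the face of the C–O bond (chain cis to OH, setting the quaternary centre), the enolate is C-allylated, and NaOMe equilibrates the α-centre to the isomer with the allyl group equatorial and trans to the chain.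

Step 8
Reactants: 17 (2R,3R,4S)-4-hydroxy-3,4-dimethyl-2-(prop-2-en-1-yl)-3-SC-cyclohexan-1-one, 18 isopropenylmagnesium bromide
Product: 20 (1S,2R,3R,4S)-1,2-dimethyl-4-(prop-1-en-2-yl)-3-(prop-2-en-1-yl)-2-SC-cyclohexane-1,4-diol, via bromomagnesium alkoxide 19 (not isolated)
Conditions: 18 (3 equiv), LaCl3·2LiCl (1 equiv), THF, 0 °C
Reagents that add atoms: none
Why: Lanthanum-promoted Grignard 1,2-addition to a hindered, enolisable ketone; equatorial attack away from the axial C3 methyl is expected, but this carbinol centre is destroyed in step 11, so either epimer serves.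

Step 9
Reactants: 20 (1S,2R,3R,4S)-1,2-dimethyl-4-(prop-1-en-2-yl)-3-(prop-2-en-1-yl)-2-SC-cyclohexane-1,4-diol
Product: 22 (1S,2R,3R,4S)-3-(3-hydroxypropyl)-1,2-dimethyl-4-(prop-1-en-2-yl)-2-SC-cyclohexane-1,4-diol, via B-alkyl-9-BBN adduct 21 (not isolated)
Conditions: 9-BBN (1.3 equiv), THF, 0 → 23 °C; then NaOH, H2O2, 0 °C
Reagents that add atoms: hydrogen peroxide, OO
Why: 9-BBN hydroboration–oxidation is selective for the monosubstituted allyl alkene over the 1,1-disubstituted isopropenyl and the trisubstituted chain alkenes and gives the anti-Markovnikov primary alcohol.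

Step 10
Reactants: 22 (1S,2R,3R,4S)-3-(3-hydroxypropyl)-1,2-dimethyl-4-(prop-1-en-2-yl)-2-SC-cyclohexane-1,4-diol, 23 tetradecanoyl chloride
Product: 24 3-[(1R,2R,3S,6S)-3,6-dihydroxy-2,3-dimethyl-6-(prop-1-en-2-yl)-2-SC-cyclohexyl]propyl tetradecanoate
Conditions: 23 (1.05 equiv), pyridine, CH2Cl2, −20 → 0 °C
Reagents that add atoms: none
Why: Acylation with an acid chloride at low temperature esterifies the primary alcohol only; the two tertiary alcohols do not react.

Step 11
Reactants: 24 3-[(1R,2R,3S,6S)-3,6-dihydroxy-2,3-dimethyl-6-(prop-1-en-2-yl)-2-SC-cyclohexyl]propyl tetradecanoate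
Product: 27 3-[(1S,2R,3S,6Z)-3-hydroxy-2,3-dimethyl-6-(1-oxopropan-2-ylidene)-2-SC-cyclohexyl]propyl tetradecanoate, via tertiary chlorochromate ester 25 (not isolated), via primary allylic chlorochromate ester 26 (not isolated)
Conditions: [C5H5NH][CrO3Cl] (pyridinium chlorochromate, 3 equiv), Celite, CH2Cl2, 23 °C
Reagents that add atoms: pyridinium chlorochromate, [O-][Cr](=O)(=O)Cl.c1cc[nH+]cc1
Why: Babler–Dauben oxidative 1,3-transposition: the tertiary allylic chromate ester undergoes a [3,3] shift that forms the new C–O bond at the terminal carbon and the tetrasubstituted alkene, and the primary chromate is oxidised to the enal; the Z isomer is expected because the methyl group avoids the substituted ring carbon C1 (allylic strain), which should also be the thermodynamic preference.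

Step 12
Reactants: 27 3-[(1S,2R,3S,6Z)-3-hydroxy-2,3-dimethyl-6-(1-oxopropan-2-ylidene)-2-SC-cyclohexyl]propyl tetradecanoate
Product: 28 3-[(1S,2R,3S,6Z)-3-hydroxy-2-[(3E,5R,7E)-5-hydroxy-4,8,12-trimethyltrideca-3,7,11-trien-1-yl]-2,3-dimethyl-6-(1-oxopropan-2-ylidene)cyclohexyl]propyl tetradecanoate
Conditions: HF·pyridine, pyridine, THF, 0 → 23 °C
Reagents that add atoms: none
Why: Buffered fluoride desilylation removes the secondary silyl ether without touching the ester, the enal, the tertiary alcohol or the allylic stereocentre.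

**Compound list**

1 | 3,4-dimethylphenol | Cc1ccc(O)cc1C | starting material
2 | (4S)-4-hydroxy-3,4-dimethylcyclohexa-2,5-dien-1-one | O=C1C=C[C@](C)(O)C(C)=C1 | intermediate
3 | (4S)-4-hydroxy-3,4-dimethylcyclohex-2-en-1-one | O=C1CC[C@](C)(O)C(C)=C1 | intermediate
4 | 5-bromo-2-methylpent-2-ene | CC(C)=CCCBr | starting material
5 | (2E)-5-bromo-2-methylpent-2-en-1-ol | OC/C(C)=C/CCBr | intermediate
6 | (2E)-5-bromo-2-methylpent-2-enal | O=C/C(C)=C/CCBr | intermediate
7 | geranyl chloride, (2E)-1-chloro-3,7-dimethylocta-2,6-diene | ClC/C=C(\C)CCC=C(C)C | starting material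
8 | geranylbarium chloride | Cl[Ba]C/C=C(\C)CCC=C(C)C | intermediate
9 | rac-(3E,7E)-1-bromo-4,8,12-trimethyltrideca-3,7,11-trien-5-ol | BrCC/C=C(\C)C(O)C/C=C(\C)CCC=C(C)C | intermediate
10 | (3E,5R,7E)-1-bromo-4,8,12-trimethyltrideca-3,7,11-trien-5-ol | BrCC/C=C(\C)[C@H](O)C/C=C(\C)CCC=C(C)C | intermediate
11 | tert-butyl{[(3E,5R,7E)-1-bromo-4,8,12-trimethyltrideca-3,7,11-trien-5-yl]oxy}dimethylsilane | BrCC/C=C(\C)[C@H](O[Si](C)(C)C(C)(C)C)C/C=C(\C)CCC=C(C)C | intermediate
12 | allyl bromide, 3-bromoprop-1-ene | C=CCBr | starting material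
13 | SC-magnesium bromide (Grignard reagent of 11) | Br[Mg]CC/C=C(\C)[C@H](O[Si](C)(C)C(C)(C)C)C/C=C(\C)CCC=C(C)C | intermediate
14 | chloromagnesium (1S)-1,2-dimethyl-4-oxocyclohex-2-en-1-olate (alkoxide of 3) | O=C1CC[C@](C)(O[Mg]Cl)C(C)=C1 | intermediate
15 | magnesium enolate of the conjugate adduct: (3R,4S)-3,4-dimethyl-3-SC-cyclohex-1-ene-1,4-diol as its 1-O-MgBr and 4-O-MgCl salt | Br[Mg]OC1=C[C@@](C)(CC/C=C(\C)[C@H](O[Si](C)(C)C(C)(C)C)C/C=C(\C)CCC=C(C)C)[C@@](C)(O[Mg]Cl)CC1 | intermediate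
16 | (2S,3R,4S)-4-hydroxy-3,4-dimethyl-2-(prop-2-en-1-yl)-3-SC-cyclohexan-1-one (C2 epimer of 17) | C=CC[C@@H]1C(=O)CC[C@](C)(O)[C@]1(C)CC/C=C(\C)[C@H](O[Si](C)(C)C(C)(C)C)C/C=C(\C)CCC=C(C)C | intermediate
17 | (2R,3R,4S)-4-hydroxy-3,4-dimethyl-2-(prop-2-en-1-yl)-3-SC-cyclohexan-1-one | C=CC[C@H]1C(=O)CC[C@](C)(O)[C@]1(C)CC/C=C(\C)[C@H](O[Si](C)(C)C(C)(C)C)C/C=C(\C)CCC=C(C)C | intermediate
18 | isopropenylmagnesium bromide | CC(=C)[Mg]Br | starting material
19 | bromomagnesium alkoxide of 17 (configuration as 17) | C=CC[C@H]1C(=O)CC[C@](C)(O[Mg]Br)[C@]1(C)CC/C=C(\C)[C@H](O[Si](C)(C)C(C)(C)C)C/C=C(\C)CCC=C(C)C | intermediate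
20 | (1S,2R,3R,4S)-1,2-dimethyl-4-(prop-1-en-2-yl)-3-(prop-2-en-1-yl)-2-SC-cyclohexane-1,4-diol | C=CC[C@H]1[C@](O)(C(C)=C)CC[C@](C)(O)[C@]1(C)CC/C=C(\C)[C@H](O[Si](C)(C)C(C)(C)C)C/C=C(\C)CCC=C(C)C | intermediate
21 | B-alkyl-9-borabicyclo[3.3.1]nonane adduct of 20 at the allyl terminus (configuration as 20) | B1(C2CCCC1CCC2)CCC[C@H]1[C@](O)(C(C)=C)CC[C@](C)(O)[C@]1(C)CC/C=C(\C)[C@H](O[Si](C)(C)C(C)(C)C)C/C=C(\C)CCC=C(C)C | intermediate
22 | (1S,2R,3R,4S)-3-(3-hydroxypropyl)-1,2-dimethyl-4-(prop-1-en-2-yl)-2-SC-cyclohexane-1,4-diol | OCCC[C@H]1[C@](O)(C(C)=C)CC[C@](C)(O)[C@]1(C)CC/C=C(\C)[C@H](O[Si](C)(C)C(C)(C)C)C/C=C(\C)CCC=C(C)C | intermediate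
23 | tetradecanoyl (myristoyl) chloride | CCCCCCCCCCCCCC(Cl)=O | starting material
24 | 3-[(1R,2R,3S,6S)-3,6-dihydroxy-2,3-dimethyl-6-(prop-1-en-2-yl)-2-SC-cyclohexyl]propyl tetradecanoate | CCCCCCCCCCCCCC(=O)OCCC[C@H]1[C@](O)(C(C)=C)CC[C@](C)(O)[C@]1(C)CC/C=C(\C)[C@H](O[Si](C)(C)C(C)(C)C)C/C=C(\C)CCC=C(C)C | intermediate
25 | tertiary allylic chlorochromate ester of 24 (at the isopropenyl carbinol; configuration as 24) | CCCCCCCCCCCCCC(=O)OCCC[C@H]1[C@](O[Cr](=O)(=O)Cl)(C(C)=C)CC[C@](C)(O)[C@]1(C)CC/C=C(\C)[C@H](O[Si](C)(C)C(C)(C)C)C/C=C(\C)CCC=C(C)C | intermediate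
26 | rearranged (Z)-primary allylic chlorochromate ester (configuration as 27) | CCCCCCCCCCCCCC(=O)OCCC[C@H]1/C(=C(/C)CO[Cr](=O)(=O)Cl)CC[C@](C)(O)[C@]1(C)CC/C=C(\C)[C@H](O[Si](C)(C)C(C)(C)C)C/C=C(\C)CCC=C(C)C | intermediate
27 | 3-[(1S,2R,3S,6Z)-3-hydroxy-2,3-dimethyl-6-(1-oxopropan-2-ylidene)-2-SC-cyclohexyl]propyl tetradecanoate | CCCCCCCCCCCCCC(=O)OCCC[C@H]1/C(=C(/C)C=O)CC[C@](C)(O)[C@]1(C)CC/C=C(\C)[C@H](O[Si](C)(C)C(C)(C)C)C/C=C(\C)CCC=C(C)C | intermediate
28 | 3-[(1S,2R,3S,6Z)-3-hydroxy-2-[(3E,5R,7E)-5-hydroxy-4,8,12-trimethyltrideca-3,7,11-trien-1-yl]-2,3-dimethyl-6-(1-oxopropan-2-ylidene)cyclohexyl]propyl tetradecanoate | CCCCCCCCCCCCCC(=O)OCCC[C@H]1/C(=C(/C)C=O)CC[C@](C)(O)[C@]1(C)CC/C=C(\C)[C@H](O)C/C=C(\C)CCC=C(C)C | target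

**Step count and risks**

Total steps: 12. Longest linear sequence: 10 (steps 3 to 12, from 4).

Three steps most likely to fail:

1. Step 1 (new enantioselective dearomatization; the ee of a para attack remote from iodine is the main uncertainty). Fallback, from 1 back to 2, by known chemistry: PhI(OAc)2 in MeCN/H2O at 0 °C gives racemic 4-hydroxy-3,4-dimethylcyclohexa-2,5-dien-1-one F1, which is resolved by preparative chromatography on a chiral amylose-carbamate phase. The (S)-enantiomer is 2, and the (R)-enantiomer is discarded.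

2. Step 7 (a quaternary centre is formed next to a fully substituted carbinol carbon by a hindered, functionalised Grignard reagent; enolisation or 1,2-addition may compete). Fallback, from 11 (as its Grignard reagent 13) back to 17: the two substituents of the quaternary carbon change roles, so that only a methyl group has to be delivered, by copper, anti to a silyloxy group.
   - 3-Ethoxycyclohex-2-en-1-one F2 is methylated (LiN(iPr)2, MeI) to 3-ethoxy-6-methylcyclohex-2-en-1-one F3.
   - The potassium enolate of F3 (KN(SiMe3)2) is hydroxylated with an enantiopure (camphorsulfonyl)oxaziridine to (6S)-3-ethoxy-6-hydroxy-6-methylcyclohex-2-en-1-one F4.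
   - The sodium alkoxide of F4 (NaH) takes up 13 with CeCl3 at the carbonyl, and dilute HCl hydrolyses and dehydrates the adduct (Stork–Danheiser transposition) to (4S)-4-hydroxy-4-methyl-3-SC-cyclohex-2-en-1-one F5.
   - Me3SiOTf/Et3N gives the trimethylsilyl ether F6.
   - Me2CuLi/Me3SiCl adds methyl anti to the silyloxy group to give the silyl enol ether F7.
   - MeLi then 12 in DMPU gives the trimethylsilyl ether of 17, F8.
   - K2CO3/MeOH removes the tertiary silyl ether and equilibrates C2, returning 17.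

3. Step 11 (Z/E control, and possible acid-induced trapping of an allyl cation by the free tertiary alcohol under acidic hexavalent chromium). Fallback, from 24 back to 27: Ph3SiOReO3 (2 mol%) in Et2O at −20 °C isomerises the tertiary allylic alcohol, without oxidant and under thermodynamic control, to the (Z)-primary allylic alcohol 3-[(1S,2R,3S,6Z)-3-hydroxy-6-(1-hydroxypropan-2-ylidene)-2,3-dimethyl-2-SC-cyclohexyl]propyl tetradecanoate F9. MnO2 in CH2Cl2 then oxidises only this primary allylic alcohol to 27.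

Further compounds
F1 | step 1 | rac-4-hydroxy-3,4-dimethylcyclohexa-2,5-dien-1-one | O=C1C=CC(C)(O)C(C)=C1
F2 | step 7 | 3-ethoxycyclohex-2-en-1-one | CCOC1=CC(=O)CCC1
F3 | step 7 | rac-3-ethoxy-6-methylcyclohex-2-en-1-one | CCOC1=CC(=O)C(C)CC1
F4 | step 7 | (6S)-3-ethoxy-6-hydroxy-6-methylcyclohex-2-en-1-one | CCOC1=CC(=O)[C@@](C)(O)CC1
F5 | step 7 | (4S)-4-hydroxy-4-methyl-3-SC-cyclohex-2-en-1-one | O=C1CC[C@](C)(O)C(CC/C=C(\C)[C@H](O[Si](C)(C)C(C)(C)C)C/C=C(\C)CCC=C(C)C)=C1
F6 | step 7 | (4S)-4-methyl-3-SC-4-(trimethylsilyloxy)cyclohex-2-en-1-one | O=C1CC[C@](C)(O[Si](C)(C)C)C(CC/C=C(\C)[C@H](O[Si](C)(C)C(C)(C)C)C/C=C(\C)CCC=C(C)C)=C1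
F7 | step 7 | (3R,4S)-3,4-dimethyl-3-SC-1,4-bis(trimethylsilyloxy)cyclohex-1-ene | C[Si](C)(C)OC1=C[C@@](C)(CC/C=C(\C)[C@H](O[Si](C)(C)C(C)(C)C)C/C=C(\C)CCC=C(C)C)[C@@](C)(O[Si](C)(C)C)CC1
F8 | step 7 | (2R,3R,4S)-3,4-dimethyl-2-(prop-2-en-1-yl)-3-SC-4-(trimethylsilyloxy)cyclohexan-1-one | C=CC[C@H]1C(=O)CC[C@](C)(O[Si](C)(C)C)[C@]1(C)CC/C=C(\C)[C@H](O[Si](C)(C)C(C)(C)C)C/C=C(\C)CCC=C(C)C
F9 | step 11 | 3-[(1S,2R,3S,6Z)-3-hydroxy-6-(1-hydroxypropan-2-ylidene)-2,3-dimethyl-2-SC-cyclohexyl]propyl tetradecanoate | CCCCCCCCCCCCCC(=O)OCCC[C@H]1/C(=C(/C)CO)CC[C@](C)(O)[C@]1(C)CC/C=C(\C)[C@H](O[Si](C)(C)C(C)(C)C)C/C=C(\C)CCC=C(C)C
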